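**Retrosynthetic overview**
- Endgame: 13 comes from 12 and 12 from 11, by cleaving the O3 silyl ether and then the O5 and O7 MOM acetals. The skeleton does not change once ring C exists.
- Key cut through ring C at C3–C4 and O1–C2: 11 comes from salicylaldehyde 6 (ring A, C4 as formyl carbon, O1 as free phenol) and aryl siloxyalkyne 10 (C2 with ring B, C3 with its oxygen). They are joined by formyl C–H activation at trivalent rhodium and oxidative [4+2] annulation.
- Feature that carries the plan (flavone numbering): O1 sits on C8a, wedged between C4a and the C8 that bears the quaternary 2-methylbut-3-en-2-yl carbon, while C3 bears oxygen and C2 bears ring B. An aldehyde whose only free hydroxyl is on C8a and an alkyne with O on one carbon and aryl on the other supply all three at once.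
- The C8 quaternary carbon is set by an aromatic Claisen shift from O7 of symmetric ether 3: C6 and C8 are equivalent, the para carbon C4a is blocked by the formyl group, and the free flanking hydroxyls speed rearomatisation. A prenyl ether on the C8a oxygen is avoided, because its para carbon C6 is open and crowded phloroglucinol dienones go on by Cope shift to the linear para-prenyl phenol.
- Two MOM groups then go to O5 and O7 and leave the wedged, hydrogen-bonded C8a hydroxyl free; 10 comes from ester 7 by Kowalski homologation. Rings A and B are bought, and ring C is the only ring formed (step 5).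

Key step: step 5

Remark: in benzaldehydes 1–6 the formyl carbon is flavone C4, C1 is C4a, C2 is C8a, C3 is C8, C4 is C7, C5 is C6 and C6 is C5. The target has no stereocentre; 4 is a racemic transient.

**Step 1**
Reactants: 1 2,4,6-trihydroxybenzaldehyde; 2 3-methylbut-2-en-1-ol
Product: 3 2,6-dihydroxy-4-[(3-methylbut-2-en-1-yl)oxy]benzaldehyde
Conditions: PPh3 (1.05 equiv), DIAD (1.05 equiv), THF, 0 °C to rt
Reagents that add atoms: none
Why: Mitsunobu etherification: the 4-OH, para to the formyl group and not hydrogen-bonded to it, is the most acidic hydroxyl and should be the one alkylated, and the neutral medium avoids the C-alkylation that phloroglucinol phenoxides show with prenyl halides.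

**Step 2**
Reactants: 3 2,6-dihydroxy-4-[(3-methylbut-2-en-1-yl)oxy]benzaldehyde
Product: 5 2,4,6-trihydroxy-3-(2-methylbut-3-en-2-yl)benzaldehyde, via ortho-dienone 4 (not isolated)
Conditions: PhNEt2, argon, 190 °C, short heating; cold dilute HCl wash
Reagents that add atoms: none
Why: Aromatic Claisen rearrangement ([3,3]-sigmatropic shift with allyl inversion): the ortho carbons C3 and C5 are equivalent so only dienone 4 can form, its C3–H lies between a ketone and an enol and should be lost quickly in the basic solvent to restore ring A, and the para carbon C1 carries the formyl group, so a following Cope shift finds no hydrogen to lose and stays reversible.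

**Step 3**
Reactants: 5 2,4,6-trihydroxy-3-(2-methylbut-3-en-2-yl)benzaldehyde
Product: 6 2-hydroxy-4,6-bis(methoxymethoxy)-3-(2-methylbut-3-en-2-yl)benzaldehyde
Conditions: MOMCl (2.1 equiv), i-Pr2NEt (3 equiv), CH2Cl2, 0 °C to rt
Reagents that add atoms: methoxymethyl chloride (MOMCl), COCCl
Why: Selective MOM ether formation (O-alkylation with a chloromethyl ether): the 2-OH is wedged between the quaternary carbon and the formyl group and holds the hydrogen bond to C=O, so two equivalents of the small electrophile should go to the 4-OH and the 6-OH and leave free exactly the hydroxyl that becomes O1.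

**Step 4**
Reactants: 7 methyl 4-methoxybenzoate
Product: 10 triisopropyl{[(4-methoxyphenyl)ethynyl]oxy}silane, via lithium dibromoenolate 8 (not isolated), via lithium ynolate 9 (not isolated)
Conditions: CH2Br2, LiTMP (2.2 equiv), THF, −78 °C; n-BuLi, −78 °C to rt; TIPSCl, 0 °C to rt; cold aq NaHCO3, filtration through Et3N-washed silica
Reagents that add atoms: dibromomethane, BrCBr; triisopropylsilyl chloride (TIPSCl), CC(C)[Si](Cl)(C(C)C)C(C)C
Why: Kowalski ester homologation stopped at the ynolate: LiCHBr2 adds to the ester and gives enolate 8, Br/Li exchange triggers a 1,2-aryl shift with loss of LiBr to ynolate 9, and the bulky silyl chloride should silylate at oxygen and not at carbon.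

**Step 5**
Reactants: 6 2-hydroxy-4,6-bis(methoxymethoxy)-3-(2-methylbut-3-en-2-yl)benzaldehyde; 10 triisopropyl{[(4-methoxyphenyl)ethynyl]oxy}silane
Product: 11 5,7-bis(methoxymethoxy)-2-(4-methoxyphenyl)-8-(2-methylbut-3-en-2-yl)-3-[(triisopropylsilyl)oxy]-4H-chromen-4-one
Conditions: [Cp*RhCl2]2 (5 mol %), Cu(OAc)2 (anhydrous, 2.2 equiv), Na2CO3 (3 equiv), 4 Å MS, PhMe, 90 °C; 10 (2 equiv) added over 4 h
Reagents that add atoms: none
Why: Proposed new method: the phenoxide of 6 should bind Cp*Rh(OAc)2 formed in situ, acetate-assisted cleavage of the formyl C–H gives a five-membered acyl rhodacycle holding O1 and C4, 10 inserts into the Rh–acyl bond, C–O reductive elimination from the seven-membered rhodacycle makes O1–C2, and Cu(OAc)2 returns monovalent rhodium to the trivalent state. The closest known reaction type is the oxidative annulation of salicylaldehydes with internal diaryl and alkyl aryl alkynes to 2,3-disubstituted chromones under trivalent rhodium and divalent copper, in which an ynol silyl ether has not been shown as the partner. Ring C closes as a six-membered ring in a formal [4+2] mode, C3–C4 by migratory insertion and O1–C2 by reductive elimination, and no stereocentre is created. One insertion sense is needed, silyloxy carbon to the acyl carbon and aryl carbon to rhodium: the ynol ether has an electrophilic oxygen-bearing carbon and a nucleophilic aryl-bearing carbon, which matches the migrating acyl group and the electropositive metal, and aryl groups also prefer the metal-bound carbon in alkyl aryl alkynes. The site of O1 is fixed by the substrate, since the hydroxyl on C8a is the only free one (O5 and O7 are MOM ethers), and the vinyl group on the C8 quaternary carbon lies too far from C4 for the acyl rhodium to reach it. The acetic acid released would add to the siloxyalkyne, hence anhydrous Cu(OAc)2, carbonate and sieves as scavengers, an aprotic solvent, no silver salt and slow addition of excess 10.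

**Step 6**
Reactants: 11 5,7-bis(methoxymethoxy)-2-(4-methoxyphenyl)-8-(2-methylbut-3-en-2-yl)-3-[(triisopropylsilyl)oxy]-4H-chromen-4-one
Product: 12 3-hydroxy-5,7-bis(methoxymethoxy)-2-(4-methoxyphenyl)-8-(2-methylbut-3-en-2-yl)-4H-chromen-4-one
Conditions: TBAF (1.1 equiv), AcOH (1.1 equiv), THF, 0 °C
Reagents that add atoms: none
Why: Fluoride-mediated silyl ether cleavage: the Si–O bond to the acidic enolic O3 is broken readily by buffered TBAF, while the MOM acetals, the aryl methyl ether and the vinyl group are inert to it.

**Step 7**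
Reactants: 12 3-hydroxy-5,7-bis(methoxymethoxy)-2-(4-methoxyphenyl)-8-(2-methylbut-3-en-2-yl)-4H-chromen-4-one
Product: 13 3,5,7-trihydroxy-2-(4-methoxyphenyl)-8-(2-methylbut-3-en-2-yl)-4H-chromen-4-one
Conditions: conc. HCl (cat.), MeOH, 45 °C
Reagents that add atoms: none
Why: Acid-catalysed acetal exchange (MOM removal) in methanol: the acetal oxygens are protonated far more readily than the monosubstituted vinyl group next to the quaternary carbon, so both phenols should be released without ring closure of the 7-OH onto the alkene and without touching the 4'-methyl ether.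

**Compound list**
1 | 2,4,6-trihydroxybenzaldehyde | O=Cc1c(O)cc(O)cc1O | starting material
2 | 3-methylbut-2-en-1-ol | CC(C)=CCO | starting material
3 | 2,6-dihydroxy-4-[(3-methylbut-2-en-1-yl)oxy]benzaldehyde | CC(C)=CCOc1cc(O)c(C=O)c(O)c1 | intermediate
4 | 2,6-dihydroxy-3-(2-methylbut-3-en-2-yl)-4-oxocyclohexa-1,5-diene-1-carbaldehyde (ortho-dienone, racemic, not isolated) | O=CC1=C(O)C(C(C)(C)C=C)C(=O)C=C1O | intermediate
5 | 2,4,6-trihydroxy-3-(2-methylbut-3-en-2-yl)benzaldehyde | C=CC(C)(C)c1c(O)cc(O)c(C=O)c1O | intermediate
6 | 2-hydroxy-4,6-bis(methoxymethoxy)-3-(2-methylbut-3-en-2-yl)benzaldehyde | C=CC(C)(C)c1c(O)c(C=O)c(OCOC)cc1OCOC | intermediate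
7 | methyl 4-methoxybenzoate | COC(=O)c1ccc(OC)cc1 | starting material
8 | lithium 2,2-dibromo-1-(4-methoxyphenyl)ethen-1-olate (not isolated) | [Li+].[O-]C(=C(Br)Br)c1ccc(OC)cc1 | intermediate
9 | lithium 2-(4-methoxyphenyl)ethyn-1-olate (not isolated) | [Li+].[O-]C#Cc1ccc(OC)cc1 | intermediate
10 | triisopropyl{[(4-methoxyphenyl)ethynyl]oxy}silane | COc1ccc(C#CO[Si](C(C)C)(C(C)C)C(C)C)cc1 | intermediate
11 | 5,7-bis(methoxymethoxy)-2-(4-methoxyphenyl)-8-(2-methylbut-3-en-2-yl)-3-[(triisopropylsilyl)oxy]-4H-chromen-4-one | C=CC(C)(C)c1c(OCOC)cc(OCOC)c2c(=O)c(O[Si](C(C)C)(C(C)C)C(C)C)c(-c3ccc(OC)cc3)oc12 | intermediate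
12 | 3-hydroxy-5,7-bis(methoxymethoxy)-2-(4-methoxyphenyl)-8-(2-methylbut-3-en-2-yl)-4H-chromen-4-one | C=CC(C)(C)c1c(OCOC)cc(OCOC)c2c(=O)c(O)c(-c3ccc(OC)cc3)oc12 | intermediate
13 | 3,5,7-trihydroxy-2-(4-methoxyphenyl)-8-(2-methylbut-3-en-2-yl)-4H-chromen-4-one | C=CC(C)(C)c1c(O)cc(O)c2c(=O)c(O)c(-c3ccc(OC)cc3)oc12 | target

**Total step count:** 7. **Longest linear sequence:** 6 steps (1, 2, 3, 5, 6, 7, from 1).

**Steps most likely to fail**

**Step 5.**
- What may go wrong:
  - Protonation and acetate addition may consume the siloxyalkyne before it inserts.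
  - The insertion may take the opposite sense.
  - The acyl rhodium may lose CO.
  - The formyl group may undergo a Lewis-acid-triggered [2+2] addition to the ynol ether.
  - The crowded C8a phenoxide may bind the metal too weakly for C–H cleavage.
- Fallback (known chemistry): it sets out from 6 and comes back at 12.
  - Commercial 1-ethynyl-4-methoxybenzene and EtMgBr (THF) give bromo[(4-methoxyphenyl)ethynyl]magnesium F1.
  - Two equivalents of F1 add to 6 to give racemic 1-[2-hydroxy-4,6-bis(methoxymethoxy)-3-(2-methylbut-3-en-2-yl)phenyl]-3-(4-methoxyphenyl)prop-2-yn-1-ol F2.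
  - MnO2 in CH2Cl2 oxidises the benzylic propargylic alcohol to 1-[2-hydroxy-4,6-bis(methoxymethoxy)-3-(2-methylbut-3-en-2-yl)phenyl]-3-(4-methoxyphenyl)prop-2-yn-1-one F3.
  - Diethylamine in EtOH adds to the ynone. The enaminone closes by 6-endo addition–elimination of the C8a hydroxyl to 5,7-bis(methoxymethoxy)-2-(4-methoxyphenyl)-8-(2-methylbut-3-en-2-yl)-4H-chromen-4-one F4.
  - LDA and B(OMe)3 (THF, −78 °C) should give dimethyl [5,7-bis(methoxymethoxy)-2-(4-methoxyphenyl)-8-(2-methylbut-3-en-2-yl)-4-oxo-4H-chromen-3-yl]boronate F5.
  - H2O2/AcOH in the same flask turns F5 into 12.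

**Step 2.**
- What may go wrong:
  - The crowded dienone may go on by Cope shift to C1 with later loss of the formyl group.
  - The prenyl ether may ionise and shed its five-carbon unit.
  - The product may react further, by hydrogen transfer from a flanking hydroxyl to the vinyl group (abnormal Claisen path) or by ring closure onto it.
- Fallback: it forms the C8–C bond by cross-coupling instead of a sigmatropic shift. It sets out from 1 and comes back at 6, bypassing steps 1 to 3.
  - MOMCl (2 equiv) and i-Pr2NEt give 2-hydroxy-4,6-bis(methoxymethoxy)benzaldehyde F6.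
  - N-iodosuccinimide should iodinate ortho to the free hydroxyl to give 2-hydroxy-3-iodo-4,6-bis(methoxymethoxy)benzaldehyde F7.
  - F7 is coupled with 4,4,5,5-tetramethyl-2-(3-methylbut-2-en-1-yl)-1,3,2-dioxaborolane under Pd(OAc)2 and a bulky biaryl dialkylphosphine (K3PO4, aqueous THF). This is the γ-selective mode of Suzuki–Miyaura allylation, which joins the aryl carbon to the tertiary allyl terminus and gives 6. The doubly flanked iodide is a demanding case for this coupling.

**Step 4.**
- What may go wrong:
  - The carbenoid rearrangement may stay incomplete.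
  - Silylation may occur at carbon instead of oxygen.
  - The electron-rich ynol silyl ether may hydrolyse during work-up and purification.
- Fallback: it reaches the ynolate by oxidising an acetylide instead of homologating an ester. It sets out, in place of 7, from commercial 1-ethynyl-4-methoxybenzene and comes back at 9.
  - n-BuLi (THF, −78 °C) gives lithium (4-methoxyphenyl)acetylide F8.
  - Lithium tert-butyl peroxide (from anhydrous t-BuOOH and LiHMDS, −78 to 0 °C) transfers oxygen to the acetylide carbon and gives 9.
  - TIPSOTf at −78 °C then silylates 9 to 10.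

**Further compounds**
F1 | step 5 | bromo[(4-methoxyphenyl)ethynyl]magnesium | COc1ccc(C#C[Mg]Br)cc1
F2 | step 5 | 1-[2-hydroxy-4,6-bis(methoxymethoxy)-3-(2-methylbut-3-en-2-yl)phenyl]-3-(4-methoxyphenyl)prop-2-yn-1-ol (racemic) | C=CC(C)(C)c1c(O)c(C(O)C#Cc2ccc(OC)cc2)c(OCOC)cc1OCOC
F3 | step 5 | 1-[2-hydroxy-4,6-bis(methoxymethoxy)-3-(2-methylbut-3-en-2-yl)phenyl]-3-(4-methoxyphenyl)prop-2-yn-1-one | C=CC(C)(C)c1c(O)c(C(=O)C#Cc2ccc(OC)cc2)c(OCOC)cc1OCOC
F4 | step 5 | 5,7-bis(methoxymethoxy)-2-(4-methoxyphenyl)-8-(2-methylbut-3-en-2-yl)-4H-chromen-4-one | C=CC(C)(C)c1c(OCOC)cc(OCOC)c2c(=O)cc(-c3ccc(OC)cc3)oc12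
F5 | step 5 | dimethyl [5,7-bis(methoxymethoxy)-2-(4-methoxyphenyl)-8-(2-methylbut-3-en-2-yl)-4-oxo-4H-chromen-3-yl]boronate | C=CC(C)(C)c1c(OCOC)cc(OCOC)c2c(=O)c(B(OC)OC)c(-c3ccc(OC)cc3)oc12
F6 | step 2 | 2-hydroxy-4,6-bis(methoxymethoxy)benzaldehyde | O=Cc1c(O)cc(OCOC)cc1OCOC
F7 | step 2 | 2-hydroxy-3-iodo-4,6-bis(methoxymethoxy)benzaldehyde | O=Cc1c(O)c(I)c(OCOC)cc1OCOC
F8 | step 4 | lithium (4-methoxyphenyl)acetylide | [Li]C#Cc1ccc(OC)cc1
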